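**Retrosynthetic overview**

- The route rests on the C3–C4 bond of the γ-lactone ring (O1–C2(=O)–C3(=CH2)–C4(CO2H)–C5(chain)), which joins the methylene-bearing carbon to the carboxyl-bearing carbon.
- Target 12 comes from the mono-tert-butyl ester 11 (ester cleavage), 11 from acid 10 (oxidation of the ring CH2–O to the lactone C=O), and 10 from alcohol 9 (CH2OH to CO2H).
- Alcohol 9 comes from epoxy propargyl ether 8 by reductive epoxide opening and 5-exo-dig radical closure, which forms C3–C4 and the only ring, at the oxolane oxidation level.
- Ether 8 comes from erythro epoxy alcohol 6 and propargyl bromide 7; 6 comes from racemic alkenol 5 by kinetic resolution, which fixes C5.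
- Alkenol 5 comes from aldehyde 3 and vinylmagnesium bromide 4; 3 comes from the mono-tert-butyl diacid 1 by way of alcohol 2.

Key step: step 6

Remark: lactone numbering (O1, C2 carbonyl, C3 methylene carbon, C4 carboxyl carbon, C5 chain carbon) is used in the text; the target is the 4,5-trans acid, (2R,3S) in oxolane nomenclature. The kinetic resolution is assumed to follow its usual sense (the L-(+)-tartrate catalyst epoxidises the (S)-alkenol), so the D-(−)-tartrate is used.

**Route**

Step 1
Reactants: 1 16-tert-butoxy-16-oxohexadecanoic acid
Product: 2 tert-butyl 16-hydroxyhexadecanoate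
Conditions: BH3·SMe2, THF, 0 °C → rt; then H2O
Reagents that add atoms: none
Why: Chemoselective borane reduction of a carboxylic acid, which is activated as an acyloxyborane and reduced much faster than the hindered tert-butyl ester.

Step 2
Reactants: 2 tert-butyl 16-hydroxyhexadecanoate
Product: 3 tert-butyl 16-oxohexadecanoate
Conditions: TEMPO (cat.), PhI(OAc)2, CH2Cl2, rt
Reagents that add atoms: none
Why: TEMPO-catalysed oxidation with PhI(OAc)2 as terminal oxidant should stop cleanly at the aldehyde under neutral, anhydrous conditions and leave the tert-butyl ester untouched.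

Step 3
Reactants: 3 tert-butyl 16-oxohexadecanoate; 4 vinylmagnesium bromide
Product: 5 tert-butyl 16-hydroxyoctadec-17-enoate (racemic)
Conditions: CH2=CHMgBr, THF, −78 °C; then sat. aq. NH4Cl
Reagents that add atoms: none
Why: Grignard addition to the aldehyde at low temperature, where the hindered tert-butyl ester does not compete; the carbinol centre is formed racemic and is resolved in step 4.

Step 4
Reactants: 5 tert-butyl 16-hydroxyoctadec-17-enoate (racemic)
Product: 6 tert-butyl (16R)-16-hydroxy-16-[(2S)-oxiran-2-yl]hexadecanoate
Conditions: Ti(OiPr)4 (0.2 equiv), diisopropyl D-(−)-tartrate (0.25 equiv), tert-butyl hydroperoxide (0.45 equiv, anhydrous), 4 Å molecular sieves, CH2Cl2, −20 °C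
Reagents that add atoms: tert-butyl hydroperoxide, CC(C)(C)OO
Why: Sharpless kinetic resolution, in which the D-(−)-tartrate catalyst should epoxidise the (16R)-alkenol much faster than its enantiomer and with erythro face selectivity, so that a sub-stoichiometric charge of hydroperoxide converts only that enantiomer into the (16R, oxirane 2S) epoxy alcohol and thereby fixes the centre that becomes C5.

Step 5
Reactants: 6 tert-butyl (16R)-16-hydroxy-16-[(2S)-oxiran-2-yl]hexadecanoate; 7 propargyl bromide
Product: 8 tert-butyl (16R)-16-[(2S)-oxiran-2-yl]-16-(prop-2-yn-1-yloxy)hexadecanoate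
Conditions: propargyl bromide, NaH (added last), Bu4NI (cat.), THF, 0 °C → rt
Reagents that add atoms: none
Why: Williamson etherification of the sodium alkoxide with the reactive propargylic bromide, which in an aprotic medium at low temperature with the electrophile already present should outrun Payne rearrangement of the epoxy alkoxide and touches neither stereocentre.

Step 6
Reactants: 8 tert-butyl (16R)-16-[(2S)-oxiran-2-yl]-16-(prop-2-yn-1-yloxy)hexadecanoate
Product: 9 tert-butyl 15-[(2R,3R)-3-(hydroxymethyl)-4-methylideneoxolan-2-yl]pentadecanoate
Conditions: Cp2TiCl2 (2.5 equiv), Zn dust, THF, rt (green Cp2TiCl solution), added slowly to 8 in dilute THF, rt; then 1 M aq. HCl, 0 °C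
Reagents that add atoms: none
Why: Cp2TiCl (trivalent titanium) transfers one electron to the oxirane, whose bond from oxygen to the internal carbon breaks homolytically to give the secondary β-titanoxy radical at C4, and this radical adds to the proximal alkyne carbon of the propargyl ether before the resulting vinyl radical is quenched by hydrogen abstraction from THF or by a second Cp2TiCl and protonation on work-up. The closest known reaction type is the Cp2TiCl-mediated reductive epoxide opening with radical cyclization onto a tethered alkyne, which is established for epoxy propargyl ethers. The oxolane ring (the later lactone ring) closes in the 5-exo-dig mode through C4, C5, O1, the propargylic CH2 and the alkyne carbon that becomes C3, which forms the C3–C4 bond. The only new stereocentre is C4: the radical is planar, so the oxirane configuration is erased, and the C5 centre controls it through a chair-like 5-exo transition state in which the C5 chain sits pseudo-equatorial and the bulky titanoxymethyl group on the radical carbon turns away from it, which should give the 4,5-trans isomer. The step needs ring closure to outrun capture of the radical by a second trivalent titanium (which would end in β-elimination to the deoxygenated alkene); the fast closure of a 3-oxahex-5-ynyl radical, high dilution and slow addition of Cp2TiCl secure this, while the tert-butyl ester and the alkyne C–H are inert to the reagent.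

Step 7
Reactants: 9 tert-butyl 15-[(2R,3R)-3-(hydroxymethyl)-4-methylideneoxolan-2-yl]pentadecanoate
Product: 10 (2R,3S)-2-(15-tert-butoxy-15-oxopentadecyl)-4-methylideneoxolane-3-carboxylic acid
Conditions: CrO3, aq. H2SO4, acetone, 0 °C
Reagents that add atoms: water, O
Why: Jones oxidation of the primary alcohol to the acid through the aldehyde hydrate is fast at 0 °C, so the tert-butyl ester and the 1,1-disubstituted alkene should survive, and the adjacent centre keeps its trans arrangement, which is also the thermodynamically favoured one.

Step 8
Reactants: 10 (2R,3S)-2-(15-tert-butoxy-15-oxopentadecyl)-4-methylideneoxolane-3-carboxylic acid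
Product: 11 (2R,3S)-2-(15-tert-butoxy-15-oxopentadecyl)-4-methylidene-5-oxooxolane-3-carboxylic acid
Conditions: CrO3 (excess), pyridine, CH2Cl2, rt (CrO3·2 pyridine formed in the flask); then dilute aq. HCl work-up
Reagents that add atoms: chromium trioxide, O=[Cr](=O)=O
Why: Chromium-mediated allylic C–H oxidation, in which the ring CH2 is activated both by the ether oxygen and by the exocyclic alkene, so that hexavalent chromium as its pyridine complex should convert it selectively into the lactone carbonyl and deliver the α-methylene-γ-butyrolactone without moving the alkene.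

Step 9
Reactants: 11 (2R,3S)-2-(15-tert-butoxy-15-oxopentadecyl)-4-methylidene-5-oxooxolane-3-carboxylic acid
Product: 12 (2R,3S)-2-(14-carboxytetradecyl)-4-methylidene-5-oxooxolane-3-carboxylic acid
Conditions: CF3CO2H, CH2Cl2, 0 °C → rt
Reagents that add atoms: none
Why: Acidolysis of the tert-butyl ester with loss of 2-methylpropene under anhydrous, non-basic conditions avoids base-promoted migration of the exocyclic double bond into the ring and leaves both stereocentres untouched.

**Compound list**

1 | 16-tert-butoxy-16-oxohexadecanoic acid | OC(=O)CCCCCCCCCCCCCCC(=O)OC(C)(C)C | starting material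
2 | tert-butyl 16-hydroxyhexadecanoate | OCCCCCCCCCCCCCCCC(=O)OC(C)(C)C | intermediate
3 | tert-butyl 16-oxohexadecanoate | O=CCCCCCCCCCCCCCCC(=O)OC(C)(C)C | intermediate
4 | vinylmagnesium bromide | C=C[Mg]Br | starting material
5 | tert-butyl 16-hydroxyoctadec-17-enoate (racemic) | C=CC(O)CCCCCCCCCCCCCCC(=O)OC(C)(C)C | intermediate
6 | tert-butyl (16R)-16-hydroxy-16-[(2S)-oxiran-2-yl]hexadecanoate (erythro) | O[C@H](CCCCCCCCCCCCCCC(=O)OC(C)(C)C)[C@@H]1CO1 | intermediate
7 | propargyl bromide (3-bromoprop-1-yne) | C#CCBr | starting material
8 | tert-butyl (16R)-16-[(2S)-oxiran-2-yl]-16-(prop-2-yn-1-yloxy)hexadecanoate | C#CCO[C@H](CCCCCCCCCCCCCCC(=O)OC(C)(C)C)[C@@H]1CO1 | intermediate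
9 | tert-butyl 15-[(2R,3R)-3-(hydroxymethyl)-4-methylideneoxolan-2-yl]pentadecanoate (2,3-trans) | C=C1CO[C@H](CCCCCCCCCCCCCCC(=O)OC(C)(C)C)[C@H]1CO | intermediate
10 | (2R,3S)-2-(15-tert-butoxy-15-oxopentadecyl)-4-methylideneoxolane-3-carboxylic acid | C=C1CO[C@H](CCCCCCCCCCCCCCC(=O)OC(C)(C)C)[C@H]1C(=O)O | intermediate
11 | (2R,3S)-2-(15-tert-butoxy-15-oxopentadecyl)-4-methylidene-5-oxooxolane-3-carboxylic acid | C=C1C(=O)O[C@H](CCCCCCCCCCCCCCC(=O)OC(C)(C)C)[C@H]1C(=O)O | intermediate
12 | (2R,3S)-2-(14-carboxytetradecyl)-4-methylidene-5-oxooxolane-3-carboxylic acid | C=C1C(=O)O[C@H](CCCCCCCCCCCCCCC(=O)O)[C@H]1C(=O)O | target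

**Summary**

Total step count: 9
Longest linear sequence: 9 steps (1 → 12)

**Steps most likely to fail**

1. Step 6 (radical cyclization). The β-titanoxy radical may be captured by a second trivalent titanium before it closes, which leads to β-elimination and loss of the oxygen function, and the trans selectivity may be incomplete.
Fallback, from 8 back to 9: the same C4 radical is generated by tin hydride instead of by electron transfer. The oxirane of 8 would be opened at its terminal carbon with benzoic acid (cat. Bu4NBr, MeCN, reflux) to tert-butyl (16R,17S)-18-(benzoyloxy)-17-hydroxy-16-(prop-2-yn-1-yloxy)octadecanoate F1. The secondary alcohol would be acylated with phenyl chlorothionoformate (pyridine, DMAP, CH2Cl2) to tert-butyl (16R,17S)-18-(benzoyloxy)-17-[(phenoxycarbonothioyl)oxy]-16-(prop-2-yn-1-yloxy)octadecanoate F2. Bu3SnH with AIBN (toluene, 90 °C, slow addition) would cleave the C–O bond in a Barton–McCombie-type fragmentation, and the radical would close 5-exo-dig to tert-butyl 15-[(2R,3R)-3-[(benzoyloxy)methyl]-4-methylideneoxolan-2-yl]pentadecanoate F3. Methanolysis of the benzoate (K2CO3, MeOH, rt) would then give 9.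

2. Step 8 (allylic oxidation on the free acid). The carboxylate may bind to chromium and slow the C–H oxidation, and the exocyclic double bond may migrate into the ring during a long reaction in the presence of pyridine.
Fallback, from 10 back to 12: the ring acid is masked before the oxidation and both esters are cleaved together at the end. Acid 10 would be esterified with tert-butyl 2,2,2-trichloroacetimidate (cat. BF3·OEt2, CH2Cl2–cyclohexane, rt) to tert-butyl (2R,3S)-2-(15-tert-butoxy-15-oxopentadecyl)-4-methylideneoxolane-3-carboxylate F4. The neutral diester would be oxidised at the ring CH2 with CrO3·2 pyridine in CH2Cl2 to tert-butyl (2R,3S)-2-(15-tert-butoxy-15-oxopentadecyl)-4-methylidene-5-oxooxolane-3-carboxylate F5. CF3CO2H in CH2Cl2 would cleave both tert-butyl esters and give 12.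

3. Step 4 (kinetic resolution). The terminal vinyl carbinol turns over slowly, and discrimination between the enantiomers may be insufficient at the conversion used, so the epoxy alcohol would carry eroded enantiomeric purity into every later compound.
Fallback, from 5 back to 9: the slow-reacting enantiomer is used, because its purity rises with conversion. The resolution would be run with diisopropyl L-(+)-tartrate and about 0.6 equiv of tert-butyl hydroperoxide, so that the (S)-alkenol is consumed and tert-butyl (16R)-16-hydroxyoctadec-17-enoate F6 is recovered. Etherification with 7 (NaH, THF, 0 °C → rt) would give tert-butyl (16R)-16-(prop-2-yn-1-yloxy)octadec-17-enoate F7; no epoxide is present at this stage, so Payne rearrangement cannot occur. Epoxidation of the terminal alkene with 3-chloroperbenzoic acid (CH2Cl2, NaHCO3, rt; the alkyne reacts far more slowly) would give tert-butyl (16R)-16-(oxiran-2-yl)-16-(prop-2-yn-1-yloxy)hexadecanoate F8 as both epimers at the oxirane carbon. Both epimers form the same planar C4 radical under the conditions of step 6 and should converge on 9.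

**Further compounds**

F1 | step 6 | tert-butyl (16R,17S)-18-(benzoyloxy)-17-hydroxy-16-(prop-2-yn-1-yloxy)octadecanoate | C#CCO[C@H](CCCCCCCCCCCCCCC(=O)OC(C)(C)C)[C@@H](O)COC(=O)c1ccccc1
F2 | step 6 | tert-butyl (16R,17S)-18-(benzoyloxy)-17-[(phenoxycarbonothioyl)oxy]-16-(prop-2-yn-1-yloxy)octadecanoate | C#CCO[C@H](CCCCCCCCCCCCCCC(=O)OC(C)(C)C)[C@@H](OC(=S)Oc1ccccc1)COC(=O)c1ccccc1
F3 | step 6 | tert-butyl 15-[(2R,3R)-3-[(benzoyloxy)methyl]-4-methylideneoxolan-2-yl]pentadecanoate | C=C1CO[C@H](CCCCCCCCCCCCCCC(=O)OC(C)(C)C)[C@H]1COC(=O)c1ccccc1
F4 | step 8 | tert-butyl (2R,3S)-2-(15-tert-butoxy-15-oxopentadecyl)-4-methylideneoxolane-3-carboxylate | C=C1CO[C@H](CCCCCCCCCCCCCCC(=O)OC(C)(C)C)[C@H]1C(=O)OC(C)(C)C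
F5 | step 8 | tert-butyl (2R,3S)-2-(15-tert-butoxy-15-oxopentadecyl)-4-methylidene-5-oxooxolane-3-carboxylate | C=C1C(=O)O[C@H](CCCCCCCCCCCCCCC(=O)OC(C)(C)C)[C@H]1C(=O)OC(C)(C)C
F6 | step 4 | tert-butyl (16R)-16-hydroxyoctadec-17-enoate | C=C[C@H](O)CCCCCCCCCCCCCCC(=O)OC(C)(C)C
F7 | step 4 | tert-butyl (16R)-16-(prop-2-yn-1-yloxy)octadec-17-enoate | C=C[C@H](OCC#C)CCCCCCCCCCCCCCC(=O)OC(C)(C)C
F8 | step 4 | tert-butyl (16R)-16-(oxiran-2-yl)-16-(prop-2-yn-1-yloxy)hexadecanoate, both epimers at the oxirane carbon | C#CCO[C@H](CCCCCCCCCCCCCCC(=O)OC(C)(C)C)C1CO1
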